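The earlier runs and the new flask come from a simulation from invented constants; the scatter is artificial.

The flask is still stirring.

common to all: solid substrate 0.0020 M

| flask | protic impurity | solid reagent | remark | time |
|---|---|---|---|---|
| Tuesday's | 1 mM | 1 equiv | the very flask that is asked about, followed so far |  |
| flask | 1.00 mM | 1.00 equiv |  | 5.0 min |

Tuesday's run (percent of the solid substrate charged)

| time / s | target / % | solid substrate / % |
|---|---|---|
| 10.0 | 0.2 | 89.8 |
| 30.0 | 0.8 | 77.6 |
| 60.0 | 3.9 | 68.0 |
| 80.0 | 6.2 | 63.6 |
| 120 | 11.7 | 57.6 |

(scatter of a reading: 0.3 percentage points)

- as a solid, counted per litre of solution: solid substrate, solid reagent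
- at the start none of the solid substrate is in solution
- at the start none of the solid reagent is in solution

- maple: doubling the solubility of the solid reagent, all else as stated
- ash: doubling the solubility of the solid substrate, all else as stated
- oak: doubling the dissolution coefficient of the solid reagent, all else as stated
- cedar: doubling the dissolution coefficient of the solid substrate, all else as stated

* amount of target at 5.0 min, in percent of the solid substrate charged
* the change that raises the amount of target at 5.0 min, in percent of the solid substrate charged most ("none" if none brings more than 2 percentage points) (maple / ash / oak / cedar / none)
* amount of target at 5.0 min, in percent of the solid substrate charged, after cedar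

On Tuesday's readings, solid lost minus target leaves what stands dissolved: 30.2% of the charge at 80.0 s and 30.7% at 120 s. I call this last reading the solution's fill, the share of the charge I expect to stand dissolved in this flask while solid remains.

From above, a solution holding its fill keeps target under 69.3%. If the protic impurity, charged at 50.0% of the solid substrate, takes its whole share of the reagent, target stays under 50.0%. From below, Tuesday's target readings climb faster between 80.0 s and 120 s than between 60.0 s and 80.0 s, so I take the latest pace, held to the asked time, as my estimate of a lower edge: 36.4%. I commit to 36.4% to 50.0%, and to ash, which should double the fill.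

The forecast says 36% (29% to 43%), on my lower edge. It picks maple, holding that “ash exhausts solid substrate”, and gives 37% after cedar (30% to 44%).

The flask gives 42.7%, more than the forecast's 36%. The change ash adds 14 percentage points, more than maple's 5.3 points, and cedar gives 44.9%.

    solid substrate ⇌ dissolved substrate, rate k1*(cs1 - [dissolved substrate]) while solid is left; crystals form when [dissolved substrate] > cs1 (solubility = 0.700 mM, k = 0.0344 s⁻¹)
    dissolved substrate + partner → target (k = 13.9 M⁻¹ s⁻¹)
    partner + protic impurity → quenched reagent (k = 20.6 M⁻¹ s⁻¹)
    solid reagent ⇌ partner, rate k4*(cs4 - [partner]) while solid is left; crystals form when [partner] > cs4 (solubility = 1.60 mM, k = 0.00665 s⁻¹)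

At 1.86 min this flask makes dissolved substrate 1.02 times as fast as it uses it up, each step taken net, and at 5.00 min dissolved substrate stands at 30.8%, level with the fill of 30.7% read on Tuesday. In the neighbour charged with 40.0% of this flask's solid substrate, the equivalents of solid reagent held, the same dissolved amount as the fill is 76.7% of its charge, and at 5.00 min that neighbour holds solid substrate at 0%, dissolved substrate at 66.0% and target at 34.0%.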